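The route rests on opening the bicyclo[3.3.0]oct-1-ene made of cyclopentene ring A (C10–C14) and cyclopentane ring B (C11, C12, C15–C17) at their shared C11–C12 bond. A cobalt-catalysed Pauson–Khand cyclocarbonylation closes ring B through C11–C12 and wraps ring A around it in the same operation, using the tetrasubstituted C10=C11 alkene at the ring fusion as the alkyne retron. Its precursor is a monocyclic (S)-3-alkynylpiperidine-2,4-dione (ring D) whose quaternary C17 carries a chloroenyne and a vinyl carbinol tether. The C6 ketone then activates C7 for closure of ring C, before C6 itself is turned into the second quaternary centre.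

Key step: step 6

Atom labels used throughout: C1–C5 side chain (C3 carbinol, C5 on C6); C6 quaternary carbon carrying C20 (CH2OH); C7 methine; C8, C9; C10=C11; C12 methine; C13, C14; C15 methine carrying C21 (CH2OH); C16; C17 quaternary; C18 (NCH2 on C17) and C19 (NCH2 on C7). Ring A = C10–C11–C12–C13–C14, ring B = C11–C12–C15–C16–C17, ring C = C6–C7–C8–C9–C10–C11–C17, ring D = C6–C7–C19–N–C18–C17.

Remark on the chemistry: the epimeric mixtures at C15 (8, 10), at C12/C15 (12, 13), at C14 (15) and at C6 (21) are carried on as such, because each of these centres is flattened or replaced before it matters.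

Step 1
Reactants: 1 1-methylpiperidine-2,4-dione; 2 tert-butyl 2-(bromomethyl)prop-2-enoate
Product: 3 tert-butyl 2-[(1-methyl-2,4-dioxopiperidin-3-yl)methyl]prop-2-enoate (racemic)
Conditions: K2CO3, acetone, 0 °C to rt (1 in excess)
Reagents that add atoms: 2 tert-butyl 2-(bromomethyl)prop-2-enoate, C=C(CBr)C(=O)OC(C)(C)C
Why: C-alkylation of the doubly stabilised C17 carbanion of the cyclic β-keto lactam by SN2′ addition–elimination on the 2-(bromomethyl)acrylate, with excess 1 holding back dialkylation.

Step 2
Reactants: 3 tert-butyl 2-[(1-methyl-2,4-dioxopiperidin-3-yl)methyl]prop-2-enoate; 4 1-[(trimethylsilyl)ethynyl]-1,2-benziodoxol-3(1H)-one (TMS-EBX)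
Product: 5 tert-butyl 2-{[(3S)-3-ethynyl-1-methyl-2,4-dioxopiperidin-3-yl]methyl}prop-2-enoate
Conditions: KF, 4,4-dibutyl-2,6-bis(3,4,5-trifluorophenyl)-4,5-dihydro-3H-dinaphtho[2,1-c:1′,2′-e]azepinium bromide (5 mol%, enantiomer chosen to give 3S), toluene, −40 °C
Reagents that add atoms: 4 TMS-EBX, C[Si](C)(C)C#CI1OC(=O)c2ccccc12
Why: electrophilic α-ethynylation of a β-dicarbonyl enolate by the ethynylbenziodoxolone that fluoride releases from 4, run under asymmetric phase-transfer catalysis so that the chiral ammonium enolate ion pair exposes one face of C17 and sets the quaternary centre as 3S.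

Step 3
Reactants: 5 tert-butyl 2-{[(3S)-3-ethynyl-1-methyl-2,4-dioxopiperidin-3-yl]methyl}prop-2-enoate
Product: 6 tert-butyl 3-[(3S)-3-ethynyl-1-methyl-2,4-dioxopiperidin-3-yl]-2-oxopropanoate
Conditions: OsO4 (cat.), NaIO4, 2,6-lutidine, dioxane/H2O, rt
Reagents that add atoms: osmium tetroxide, O=[Os](=O)(=O)=O; sodium periodate, [Na+].[O-]I(=O)(=O)=O
Why: Lemieux–Johnson cleavage of the 1,1-disubstituted acrylate alkene to the α-keto ester, osmylation of the alkene being much faster than that of the terminal alkyne.

Step 4
Reactants: 6 tert-butyl 3-[(3S)-3-ethynyl-1-methyl-2,4-dioxopiperidin-3-yl]-2-oxopropanoate; 7 vinylmagnesium bromide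
Product: 8 tert-butyl 2-{[(3S)-3-ethynyl-1-methyl-2,4-dioxopiperidin-3-yl]methyl}-2-hydroxybut-3-enoate (both C15 epimers)
Conditions: THF, −78 °C; then H2O
Reagents that add atoms: 7 vinylmagnesium bromide, C=C[Mg]Br
Why: Grignard 1,2-addition to the ketone of the α-keto ester, by far the most electrophilic carbonyl present (the C6 ketone is neopentyl, the tert-butyl ester and the lactam are inert at −78 °C), which installs the C12=C13 vinyl group and C21 on C15.

Step 5
Reactants: 8 tert-butyl 2-{[(3S)-3-ethynyl-1-methyl-2,4-dioxopiperidin-3-yl]methyl}-2-hydroxybut-3-enoate; 9 (Z)-1,2-dichloroethene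
Product: 10 tert-butyl 2-({(3S)-3-[(3Z)-4-chlorobut-3-en-1-yn-1-yl]-1-methyl-2,4-dioxopiperidin-3-yl}methyl)-2-hydroxybut-3-enoate (C15 epimers)
Conditions: 9 (excess), Pd(PPh3)4 (cat.), CuI (cat.), i-Pr2NH, THF, rt
Reagents that add atoms: 9 (Z)-1,2-dichloroethene, Cl/C=C\Cl
Why: Sonogashira coupling of the terminal alkyne with one C–Cl bond of the dichloroalkene, a coupling that stops at the monocoupled chloroenyne with retention of the Z geometry and so attaches C9 and C8 to C10.

Step 6
Reactants: 10 tert-butyl 2-({(3S)-3-[(3Z)-4-chlorobut-3-en-1-yn-1-yl]-1-methyl-2,4-dioxopiperidin-3-yl}methyl)-2-hydroxybut-3-enoate; 11 carbon monoxide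
Product: 12 spirocyclic Pauson–Khand enone: ring B of a bicyclo[3.3.0]oct-1-en-3-one (C14 ketone, C10=C11, C10 carrying the (Z)-2-chlorovinyl group, C12–H, C15 carrying OH and CO2t-Bu) shares C17 with the (S)-1-methylpiperidine-2,4-dione; epimers at C12 and C15
Conditions: Co2(CO)8 (20 mol%), tetramethylthiourea, CO (1 atm), benzene, 70 °C
Reagents that add atoms: 11 carbon monoxide, [C-]#[O+]
Why: The alkyne of 10 is taken up as its dicobalt hexacarbonyl complex, the pendant C12=C13 vinyl group coordinates and inserts so that C11 bonds to C12, carbon monoxide then inserts at C13 and reductive elimination joins C14 to C10, the thiourea additive turning the cobalt over under CO (intramolecular Pauson–Khand [2+2+1] cyclocarbonylation of a 1,6-enyne, the closest known type being catalytic Co2(CO)8 cyclisations of gem-disubstituted enynes). Ring B closes in the 5-exo sense through the C11–C12 bond and ring A closes around it through the C13–C14 and C14–C10 bonds, so that the bicyclo[3.3.0]oct-1-en-3-one appears in one operation with the tetrasubstituted C10=C11 alkene already in place. The fully substituted carbons C17 and C15 that flank the tether hold alkyne and alkene together (Thorpe–Ingold effect) and favour the cyclisation. The only new stereocentre, C12, is expected to form as a mixture relative to C17 and C15, and no control is asked of this step because C12 and C15 are both flattened in step 7 and reset together in step 14. The selectivity that is needed is chemoselectivity for the tether vinyl group over the chlorovinyl group conjugated to the alkyne, and geometry secures it, since only the 1,6-relationship lets the insertion close a five-membered ring.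

Step 7
Reactants: 12 spirocyclic Pauson–Khand enone
Product: 14 spirocyclic dienone ester (C14 ketone conjugated through C10=C11 and C12=C15 to CO2t-Bu; C10 carrying the (Z)-2-chlorovinyl group; (S) at C17), via mesylate 13 (not isolated)
Conditions: MsCl, Et3N, CH2Cl2, 0 °C; then DBU, rt
Reagents that add atoms: none
Why: sulfonylation of the tertiary alcohol followed by vinylogous E1cB elimination through the extended enolate of the enone (C12–H is γ to the C14 ketone), which converges all C12/C15 epimers on one conjugated dienone ester.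

Step 8
Reactants: 14 spirocyclic dienone ester
Product: 15 spirocyclic dienyl alcohol (C14 carbinol, both epimers; C6 ketone intact)
Conditions: NaBH4, CeCl3·7H2O, MeOH, −40 °C
Reagents that add atoms: none
Why: Luche 1,2-reduction, which takes the conjugated C14 ketone in preference to the saturated, neopentyl C6 ketone.

Step 9
Reactants: 15 spirocyclic dienyl alcohol
Product: 16 spirocyclic diene ester (C14 methylene; C10=C11–C12=C15–CO2t-Bu; C10 carrying the (Z)-2-chlorovinyl group; ring D still the (S)-piperidine-2,4-dione)
Conditions: Et3SiH, BF3·OEt2, CH2Cl2, −78 °C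
Reagents that add atoms: none
Why: ionic deoxygenation of the dienylic alcohol, hydride being delivered to the least hindered terminus C14 of the delocalised cation so that the fully substituted, ester-conjugated diene is kept.

Step 10
Reactants: 16 spirocyclic diene ester
Product: 17 tetracyclic triene keto lactam (ring C closed by the C7–C8 bond; C8=C9, C10=C11 and C12=C15 alkenes; C6 ketone bridge; C18 lactam)
Conditions: Pd2(dba)3 (cat.), 2-dicyclohexylphosphino-2′,4′,6′-triisopropylbiphenyl (cat.), NaOt-Bu, toluene, 80 °C
Reagents that add atoms: none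
Why: palladium-catalysed intramolecular α-alkenylation of a ketone enolate with a vinyl chloride, a reaction type used to build bridged ketones, in which C7 is the only enolisable position of the C6 ketone and the new C7–C8 bond can form only on the face of ring D that carries the C11 arm, so that the C7 configuration follows from C17.

Step 11
Reactants: 17 tetracyclic triene keto lactam
Product: 18 tetracyclic diene keto lactam (C8–C9 saturated)
Conditions: H2 (1 atm), RhCl(PPh3)3 (cat.), benzene/EtOH, rt
Reagents that add atoms: none
Why: homogeneous hydrogenation with RhCl(PPh3)3, which reduces the cis-disubstituted C8=C9 alkene and leaves the two tetrasubstituted alkenes untouched.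

Step 12
Reactants: 18 tetracyclic diene keto lactam; 19 (methoxymethyl)triphenylphosphonium chloride
Product: 21 tetracyclic aldehyde (C6–H carrying the formyl carbon C20; both C6 epimers), via enol ether 20 (not isolated)
Conditions: 19, KN(SiMe3)2, THF, 0 °C to rt; then 1 M HCl, THF, rt
Reagents that add atoms: 19 (methoxymethyl)triphenylphosphonium chloride, COC[P+](c1ccccc1)(c1ccccc1)c1ccccc1.[Cl-]; water, O
Why: Wittig methoxymethylenation of the bridging C6 ketone followed by hydrolysis of the enol ether, a one-carbon homologation that brings in C20 at the aldehyde level.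

Step 13
Reactants: 21 tetracyclic aldehyde; 22 pent-1-en-3-one
Product: 23 tetracyclic keto aldehyde (quaternary C6 carrying the formyl group C20 on the side of the carbocyclic bridge and the 3-oxopentyl chain C5–C1 on the side of the lactam bridge)
Conditions: KOt-Bu (10 mol%), t-BuOH/THF, 0 °C
Reagents that add atoms: 22 pent-1-en-3-one, CCC(=O)C=C
Why: Michael addition of the aldehyde enolate to the vinyl ketone creates the quaternary C6, the acceptor being expected to approach over the lactam bridge, where C6 is flanked by the planar C18 carbonyl and a single axial hydrogen on C19, and not over the carbocyclic bridge with its C8 and C9 methylene hydrogens.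

Step 14
Reactants: 23 tetracyclic keto aldehyde
Product: 24 tetracyclic keto aldehyde with C12–H and C15–H cis (both on the face of ring B opposite the C6 bridge; C10=C11 kept)
Conditions: H2 (50 bar), [Ir(cod)(PCy3)(py)][B(C6H3(CF3)2)4] (cat.), CH2Cl2, rt
Reagents that add atoms: none
Why: hydrogenation of a fully substituted conjugated diene ester at its ester-bearing C12=C15 bond only, a reaction type known with cationic iridium catalysts, with syn addition from the face of ring B away from the C6 bridge and its C20 substituent setting both C12 and C15.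

Step 15
Reactants: 24 tetracyclic keto aldehyde with C12–H and C15–H cis
Product: 25 (3S)-hydroxy aldehyde (open-chain tautomer shown)
Conditions: (S)-selective NADPH-dependent ketoreductase, NADP+ (cat.), propan-2-ol, phosphate buffer (pH 7), DMSO (co-solvent), 30 °C
Reagents that add atoms: none
Why: enzymatic ketone reduction under reagent control, the small (ethyl) and large (CH2CH2-polycycle) binding pockets of the enzyme giving the 3S carbinol, while the neopentyl aldehyde on the quaternary bridge carbon is not expected to fit the active site.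

Step 16
Reactants: 25 (3S)-hydroxy aldehyde
Product: 26 CNP0221997.1 (target)
Conditions: LiAlH4, THF, reflux; then aq. NaOH
Reagents that add atoms: none
Why: global hydride reduction that turns the lactam into the C18 methylene of the N-methylpiperidine, the tert-butyl ester into the C21 carbinol and the aldehyde into the C20 carbinol, the ester being reduced faster than C15 can enolise.

Compound list
1 | 1-methylpiperidine-2,4-dione | CN1CCC(=O)CC1=O | starting material
2 | tert-butyl 2-(bromomethyl)prop-2-enoate | C=C(CBr)C(=O)OC(C)(C)C | starting material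
3 | tert-butyl 2-[(1-methyl-2,4-dioxopiperidin-3-yl)methyl]prop-2-enoate (racemic) | C=C(C(=O)OC(C)(C)C)CC1C(=O)CCN(C)C1=O | intermediate
4 | 1-[(trimethylsilyl)ethynyl]-1,2-benziodoxol-3(1H)-one (TMS-EBX) | C[Si](C)(C)C#CI1OC(=O)c2ccccc12 | starting material
5 | tert-butyl 2-{[(3S)-3-ethynyl-1-methyl-2,4-dioxopiperidin-3-yl]methyl}prop-2-enoate | C=C(C(=O)OC(C)(C)C)C[C@](C#C)(C(=O)CC1)C(=O)N1C | intermediate
6 | tert-butyl 3-[(3S)-3-ethynyl-1-methyl-2,4-dioxopiperidin-3-yl]-2-oxopropanoate | O=C(C(=O)OC(C)(C)C)C[C@](C#C)(C(=O)CC1)C(=O)N1C | intermediate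
7 | vinylmagnesium bromide | C=C[Mg]Br | starting material
8 | tert-butyl 2-{[(3S)-3-ethynyl-1-methyl-2,4-dioxopiperidin-3-yl]methyl}-2-hydroxybut-3-enoate (C15 epimers) | C=CC(O)(C(=O)OC(C)(C)C)C[C@](C#C)(C(=O)CC1)C(=O)N1C | intermediate
9 | (Z)-1,2-dichloroethene | Cl/C=C\Cl | starting material
10 | tert-butyl 2-({(3S)-3-[(3Z)-4-chlorobut-3-en-1-yn-1-yl]-1-methyl-2,4-dioxopiperidin-3-yl}methyl)-2-hydroxybut-3-enoate (C15 epimers) | C=CC(O)(C(=O)OC(C)(C)C)C[C@](C#C/C=C\Cl)(C(=O)CC1)C(=O)N1C | intermediate
11 | carbon monoxide | [C-]#[O+] | starting material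
12 | spirocyclic Pauson–Khand enone (rings A and B on the (S)-piperidine-2,4-dione; C14 ketone; C15 carrying OH and CO2t-Bu; C12/C15 epimers) | Cl\C=C/C3=C4C(CC3=O)C(O)(C(=O)OC(C)(C)C)C[C@]4(C(=O)CC1)C(=O)N1C | intermediate
13 | C15 methanesulfonate of 12 | Cl\C=C/C3=C4C(CC3=O)C(OS(C)(=O)=O)(C(=O)OC(C)(C)C)C[C@]4(C(=O)CC1)C(=O)N1C | intermediate
14 | spirocyclic dienone ester (C14 ketone, C10=C11, C12=C15, CO2t-Bu on C15) | Cl\C=C/C3=C4C(CC3=O)=C(C(=O)OC(C)(C)C)C[C@]4(C(=O)CC1)C(=O)N1C | intermediate
15 | spirocyclic dienyl alcohol (C14 carbinol, both epimers) | Cl\C=C/C3=C4C(CC3O)=C(C(=O)OC(C)(C)C)C[C@]4(C(=O)CC1)C(=O)N1C | intermediate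
16 | spirocyclic diene ester (C14 methylene, (Z)-2-chlorovinyl on C10) | Cl\C=C/C3=C4C(CC3)=C(C(=O)OC(C)(C)C)C[C@]4(C(=O)CC1)C(=O)N1C | intermediate
17 | tetracyclic triene keto lactam (rings A–D; C8=C9, C10=C11, C12=C15; C6 ketone; C18 lactam) | O=C1[C@H]2C=CC3=C4C(CC3)=C(C(=O)OC(C)(C)C)C[C@]41C(=O)N(C)C2 | intermediate
18 | tetracyclic diene keto lactam (C8–C9 saturated) | O=C1[C@H]2CCC3=C4C(CC3)=C(C(=O)OC(C)(C)C)C[C@]41C(=O)N(C)C2 | intermediate
19 | (methoxymethyl)triphenylphosphonium chloride | COC[P+](c1ccccc1)(c1ccccc1)c1ccccc1.[Cl-] | starting material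
20 | methyl enol ether at C6 of 18 (C6=CH–OMe, E/Z) | COC=C1[C@H]2CCC3=C4C(CC3)=C(C(=O)OC(C)(C)C)C[C@]41C(=O)N(C)C2 | intermediate
21 | tetracyclic aldehyde (C6–H carrying CHO, C6 epimers) | O=CC1[C@H]2CCC3=C4C(CC3)=C(C(=O)OC(C)(C)C)C[C@]41C(=O)N(C)C2 | intermediate
22 | pent-1-en-3-one (ethyl vinyl ketone) | CCC(=O)C=C | starting material
23 | tetracyclic keto aldehyde (quaternary C6 with formyl C20 and 3-oxopentyl chain) | CCC(=O)CC[C@]1(C=O)[C@H]2CCC3=C4C(CC3)=C(C(=O)OC(C)(C)C)C[C@]41C(=O)N(C)C2 | intermediate
24 | tetracyclic keto aldehyde with C12–H and C15–H cis | CCC(=O)CC[C@]1(C=O)[C@H]2CCC3=C4[C@@H](CC3)[C@@H](C(=O)OC(C)(C)C)C[C@]41C(=O)N(C)C2 | intermediate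
25 | (3S)-hydroxy aldehyde (lactam and tert-butyl ester still present) | CC[C@H](O)CC[C@]1(C=O)[C@H]2CCC3=C4[C@@H](CC3)[C@@H](C(=O)OC(C)(C)C)C[C@]41C(=O)N(C)C2 | intermediate
26 | CNP0221997.1 | CC[C@H](O)CC[C@]1(CO)[C@H]2CCC3=C4[C@@H](CC3)[C@@H](CO)C[C@]41CN(C)C2 | target

Total step count: 16. Longest linear sequence: 16 steps (1 to 26).

Steps most likely to fail

Step 2: the enantiomeric excess may be too low, because a background reaction of the potassium enolate outside the chiral ion pair erodes the selectivity. The fallback sets out from 3 and uses an activated haloalkyne instead of the iodane. Alkynylation with allyl 3-chloroprop-2-ynoate under cinchona-alkaloid-derived phase-transfer catalysis proceeds by conjugate addition–elimination, a reaction type that gives high enantioselectivity with cyclic β-dicarbonyl compounds, and should give the alkynoate F1. Deallylation with zerovalent palladium (Pd(PPh3)4, PhSiH3) should give the propiolic acid F2, and CuCl-catalysed protodecarboxylation comes back to the route at 5.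

Step 10: the palladium enolate may fail to close the seven-membered ring, since reductive elimination from the large palladacycle is slow and hydrodechlorination or oligomerisation can take over. The fallback sets out from 16 and closes the ring by SN2 alkylation instead of cross-coupling. Diimide reduction (TsNHNH2, NaOAc, DME/H2O, reflux) of the cis-disubstituted chlorovinyl alkene should give the chloroethyl compound F3, and intramolecular alkylation of the C6 ketone enolate at C7 (KOt-Bu, NaI, THF) comes back to the route at 18, so that step 11 is no longer needed.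

Step 13: the facial selectivity at C6 may be poor or reversed, attack over the carbocyclic bridge giving the C6 epimer. The fallback sets out from 21 and uses the same facial preference the other way round, by bringing in C20 last. Hydroxymethylation with aqueous formaldehyde (pyrrolidine cat.) should give the hydroxymethyl aldehyde F4, in which the aldehyde carbon is now C5 and the new CH2OH is C20. Horner–Wadsworth–Emmons olefination with diethyl (2-oxobutyl)phosphonate (LiCl, DBU) should give the enone F5, and CBS reduction ((R)-2-methyl-CBS-oxazaborolidine, catecholborane) the (S)-allylic alcohol F6. Hydrogenation as in step 14, which also saturates C4=C5, should give the hydroxy ester F7, and LiAlH4 as in step 16 comes back to the route at 26.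

Further compounds
F1 | step 2 | prop-2-enyl 3-[(3S)-3-{2-[(tert-butoxy)carbonyl]prop-2-en-1-yl}-1-methyl-2,4-dioxopiperidin-3-yl]prop-2-ynoate | C=C(C(=O)OC(C)(C)C)C[C@](C#CC(=O)OCC=C)(C(=O)CC1)C(=O)N1C
F2 | step 2 | 3-[(3S)-3-{2-[(tert-butoxy)carbonyl]prop-2-en-1-yl}-1-methyl-2,4-dioxopiperidin-3-yl]prop-2-ynoic acid | C=C(C(=O)OC(C)(C)C)C[C@](C#CC(=O)O)(C(=O)CC1)C(=O)N1C
F3 | step 10 | spirocyclic diene ester with a 2-chloroethyl group on C10 | ClCCC3=C4C(CC3)=C(C(=O)OC(C)(C)C)C[C@]4(C(=O)CC1)C(=O)N1C
F4 | step 13 | tetracyclic hydroxymethyl aldehyde (C6 carrying CHO as C5 and CH2OH as C20) | O=C[C@]1(CO)[C@H]2CCC3=C4C(CC3)=C(C(=O)OC(C)(C)C)C[C@]41C(=O)N(C)C2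
F5 | step 13 | tetracyclic (E)-enone (C4=C5, C3 ketone) | CCC(=O)/C=C/[C@]1(CO)[C@H]2CCC3=C4C(CC3)=C(C(=O)OC(C)(C)C)C[C@]41C(=O)N(C)C2
F6 | step 13 | tetracyclic (3S)-allylic alcohol | CC[C@H](O)/C=C/[C@]1(CO)[C@H]2CCC3=C4C(CC3)=C(C(=O)OC(C)(C)C)C[C@]41C(=O)N(C)C2
F7 | step 13 | tetracyclic (3S)-hydroxy ester with C12–H and C15–H cis (lactam and tert-butyl ester present) | CC[C@H](O)CC[C@]1(CO)[C@H]2CCC3=C4[C@@H](CC3)[C@@H](C(=O)OC(C)(C)C)C[C@]41C(=O)N(C)C2
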